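**Plan**

- Retrosynthesis: the eight benzyl ethers are cut last and the C4 carbonyl is traced back to a 4-methoxy group. Ring C of the flavanone is then opened at O1–C2 and C3–C4 into salicylaldehyde 2, trimethyl orthoformate 16 and biaryl styrene 15. Styrene 15 is cut at the aryl–aryl bond (ring B C6' to flavone C8) into 8-iodoflavone 10 and vinylaryl boronate 14.
- Enabling feature: in the flavanone, O1 and C4 sit on the adjacent carbons C8a and C4a of phloroglucinol ring A, and C2 is benzylic to ring B. A ring A ortho-quinone methide (O1=C8a–C4a=C4) therefore supplies the heterodiene and a ring B vinyl group supplies C2–C3.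
- Forward order: the pyranone ring of the luteolin unit is built first (chalcone, oxidative cyclisation), the biaryl bond is joined by Suzuki coupling, and flavanone ring C is closed by the (4+2) step. The C4 oxidation level and the phenols are adjusted at the end.
- Stereochemistry: the only stereocentre of the target, C2 (R), is set in the cycloaddition by a chiral counteranion. C4 of the cycloadduct is transient and is erased on oxidation.

Key step: step 10

Assumption: the target carries no axial descriptor, so the tri-ortho-substituted biaryl axis is treated as stereochemically unassigned and compounds from 15 onward are handled as rotamer mixtures where these arise.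

**Route**

Step 1
Reactants: 1 2,4,6-trihydroxybenzaldehyde
Product: 2 2-hydroxy-4,6-bis(benzyloxy)benzaldehyde
Conditions: BnBr (2.1 equiv), K2CO3, DMF, 0 °C to rt
Reagents that add atoms: benzyl bromide, BrCc1ccccc1
Why: Williamson etherification, in which the 4-OH and one ortho OH are alkylated while the remaining ortho OH, hydrogen-bonded to the formyl group, is the least nucleophilic and stays free.

Step 2
Reactants: 3 2,4,6-trihydroxyacetophenone
Product: 4 1-[2-hydroxy-4,6-bis(benzyloxy)phenyl]ethanone
Conditions: BnBr (2.1 equiv), K2CO3, DMF, rt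
Reagents that add atoms: benzyl bromide, BrCc1ccccc1
Why: Williamson etherification with the same chelation-based selectivity as in step 1, leaving the hydroxyl that later becomes O1 of the flavone.

Step 3
Reactants: 4 1-[2-hydroxy-4,6-bis(benzyloxy)phenyl]ethanone
Product: 5 1-[2-hydroxy-3-iodo-4,6-bis(benzyloxy)phenyl]ethanone
Conditions: BnMe3N+ ICl2−, NaHCO3, CH2Cl2/MeOH, rt
Reagents that add atoms: benzyltrimethylammonium dichloroiodate, C[N+](C)(C)Cc1ccccc1.Cl[I-]Cl
Why: Electrophilic aromatic iodination, which on 2-hydroxy-4,6-dialkoxyacetophenones is known to go to C3 (ortho to the free phenol, para to the 6-alkoxy group), the carbon that becomes C8 of the flavone.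

Step 4
Reactants: 5 1-[2-hydroxy-3-iodo-4,6-bis(benzyloxy)phenyl]ethanone; 6 3,4-bis(benzyloxy)benzaldehyde
Product: 7 (E)-1-[2-hydroxy-3-iodo-4,6-bis(benzyloxy)phenyl]-3-[3,4-bis(benzyloxy)phenyl]prop-2-en-1-one
Conditions: KOH, EtOH/THF, rt
Reagents that add atoms: none
Why: Claisen–Schmidt condensation of the methyl ketone enolate with a non-enolisable aldehyde, with E1cB dehydration giving the E-chalcone.

Step 5
Reactants: 7 (E)-2'-hydroxy-3'-iodochalcone
Product: 10 5,7-bis(benzyloxy)-2-[3,4-bis(benzyloxy)phenyl]-8-iodo-4H-chromen-4-one, via 8-iodoflavanone 8 (not isolated), via 3,8-diiodoflavanone 9 (not isolated)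
Conditions: I2 (10 mol %), DMSO, 120 °C
Reagents that add atoms: none
Why: Iodine-catalysed oxidative cyclisation of a 2'-hydroxychalcone (oxa-Michael closure, α-iodination, loss of HI, with DMSO re-oxidising iodide), in which the catalytic iodine loading keeps HI low so that the benzyl ethers and the aryl iodide should survive.

Step 6
Reactants: 6 3,4-bis(benzyloxy)benzaldehyde
Product: 11 4,5-bis(benzyloxy)-2-bromobenzaldehyde
Conditions: Br2, NaOAc, AcOH, rt
Reagents that add atoms: bromine, BrBr
Why: Electrophilic aromatic bromination, directed para to the 3-benzyloxy group as in the bromination of 3,4-dialkoxybenzaldehydes, with acetate buffering the HBr.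

Step 7
Reactants: 11 4,5-bis(benzyloxy)-2-bromobenzaldehyde
Product: 12 1,2-bis(benzyloxy)-4-bromo-5-vinylbenzene
Conditions: Ph3PCH3Br, KOt-Bu, THF, 0 °C to rt
Reagents that add atoms: methyltriphenylphosphonium bromide, C[P+](c1ccccc1)(c1ccccc1)c1ccccc1.[Br-]
Why: Wittig methylenation of an aryl aldehyde with a non-stabilised ylide, done before the flavone is present so that no competing electrophile is in the flask.

Step 8
Reactants: 12 1,2-bis(benzyloxy)-4-bromo-5-vinylbenzene
Product: 14 2-[4,5-bis(benzyloxy)-2-vinylphenyl]-4,4,5,5-tetramethyl-1,3,2-dioxaborolane, via aryllithium 13 (not isolated)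
Conditions: n-BuLi, THF, −78 °C; then i-PrOBpin, −78 °C to rt; aq. NH4Cl
Reagents that add atoms: 2-isopropoxy-4,4,5,5-tetramethyl-1,3,2-dioxaborolane, CC(C)OB1OC(C)(C)C(C)(C)O1
Why: Bromine–lithium exchange outruns carbolithiation of the vinyl group and benzylic deprotonation at −78 °C, and the aryllithium is trapped by the borate ester to give the pinacol boronate.

Step 9
Reactants: 10 8-iodoflavone; 14 vinylaryl pinacol boronate
Product: 15 5,7-bis(benzyloxy)-2-[3,4-bis(benzyloxy)phenyl]-8-[4,5-bis(benzyloxy)-2-vinylphenyl]-4H-chromen-4-one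
Conditions: Pd(OAc)2 (5 mol %), SPhos (10 mol %), K3PO4, toluene/H2O, 90 °C
Reagents that add atoms: none
Why: Suzuki–Miyaura coupling, in which SPhos-ligated zerovalent palladium is known to join aryl iodides flanked by two oxygen substituents to ortho-substituted boronates, while the vinyl group and the flavone tolerate aqueous phosphate.

Step 10
Reactants: 2 2-hydroxy-4,6-bis(benzyloxy)benzaldehyde; 16 trimethyl orthoformate; 15 biaryl styrene
Product: 19 (2R,4R)-cis-4-methoxyflavan octabenzyl ether, via dimethyl acetal 17 (not isolated), via methoxy ortho-quinone methide 18 (not isolated)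
Conditions: 2 (1.5 equiv), HC(OMe)3 (2 equiv), confined BINOL-derived imidodiphosphorimidate acid (10 mol %, antipode selected for 2R), 5 Å MS, CHCl3, −30 °C
Reagents that add atoms: trimethyl orthoformate (compound 16), COC(OC)OC
Why: Proposed new method: the acid turns 2 and 16 into acetal 17, which ionises with loss of methanol to the methoxy ortho-quinone methide 18, held as a hydroxyaryl oxocarbenium ion pair with the chiral anion; the CH2 terminus of the electron-rich styrene 15 bonds to the cationic carbon (C3–C4) and the phenol oxygen then closes onto the para-benzyloxy-stabilised benzylic carbon (O1–C2), an asynchronous inverse-electron-demand hetero-Diels–Alder reaction. The closest known reactions are the racemic acid-catalysed three-component synthesis of cis-4-alkoxy-2-arylchromans from salicylaldehydes, orthoformates and styrenes and the chiral phosphoric acid catalysed (4+2) cycloadditions of ortho-quinone methides with activated styrenes; enantiocontrol with a styrene that offers no hydrogen-bonding handle is the untested part. Ring C closes in the (4+2) mode, which in the stepwise limit is a 6-exo-trig capture of the benzylic cation by the phenol oxygen. C4 is fixed by the face of the oxocarbenium ion left open by the counteranion during C–C bond formation, and C2 follows from the endo, chair-like closure that places aryl and methoxy cis, giving (2R,4R); only C2 has to last because C4 is oxidised later. The step needs head-to-tail regioselectivity, secured by the polarisation of both partners, chemoselectivity for the terminal vinyl group over the electron-poor flavone C2=C3 bond, secured by the nucleophilicity of the para-alkoxystyrene, and enantioface selectivity, for which the substrate offers nothing and the confined anion must act alone.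

Step 11
Reactants: 19 (2R,4R)-cis-4-methoxyflavan octabenzyl ether
Product: 20 (2R)-flavan-4-ol octabenzyl ether (mixture of C4 epimers expected)
Conditions: p-TsOH·H2O (10 mol %), THF/H2O (4:1), rt
Reagents that add atoms: water, O
Why: SN1 solvolysis of a benzylic methyl ether whose cation is stabilised by the three oxygen donors of ring A, with the large excess of water capturing the cation; C2 is not involved and both C4 epimers converge in step 12.

Step 12
Reactants: 20 (2R)-flavan-4-ol octabenzyl ether
Product: 21 (2R)-flavanone octabenzyl ether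
Conditions: Dess–Martin periodinane, pyridine, CH2Cl2, 0 °C to rt
Reagents that add atoms: none
Why: Dess–Martin oxidation of a secondary benzylic alcohol under buffered conditions, too mild to open the flavanone to the chalcone, so the C2 configuration should be kept.

Step 13
Reactants: 21 (2R)-flavanone octabenzyl ether
Product: 22 CNP0228504.1, (2R)-flavanone–flavone biaryl with eight free phenols
Conditions: H2 (1 atm), Pd/C (10 wt %), THF/MeOH, rt
Reagents that add atoms: none
Why: Catalytic hydrogenolysis of the eight benzyl ethers under neutral conditions, which avoid ring-opening racemisation at C2, with the reaction stopped at full debenzylation because the flavone C2=C3 bond, the ketone and the benzylic C2–O1 bond react more slowly at atmospheric pressure.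

**Compound list**

1 | 2,4,6-trihydroxybenzaldehyde | O=Cc1c(O)cc(O)cc1O | starting material
2 | 2-hydroxy-4,6-bis(benzyloxy)benzaldehyde | O=Cc1c(O)cc(OCc2ccccc2)cc1OCc1ccccc1 | intermediate
3 | 2,4,6-trihydroxyacetophenone | CC(=O)c1c(O)cc(O)cc1O | starting material
4 | 1-[2-hydroxy-4,6-bis(benzyloxy)phenyl]ethanone | CC(=O)c1c(O)cc(OCc2ccccc2)cc1OCc1ccccc1 | intermediate
5 | 1-[2-hydroxy-3-iodo-4,6-bis(benzyloxy)phenyl]ethanone | CC(=O)c1c(O)c(I)c(OCc2ccccc2)cc1OCc1ccccc1 | intermediate
6 | 3,4-bis(benzyloxy)benzaldehyde | O=Cc1ccc(OCc2ccccc2)c(OCc2ccccc2)c1 | starting material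
7 | (E)-1-[2-hydroxy-3-iodo-4,6-bis(benzyloxy)phenyl]-3-[3,4-bis(benzyloxy)phenyl]prop-2-en-1-one | O=C(/C=C/c1ccc(OCc2ccccc2)c(OCc2ccccc2)c1)c1c(O)c(I)c(OCc2ccccc2)cc1OCc1ccccc1 | intermediate
8 | rac-5,7-bis(benzyloxy)-2-[3,4-bis(benzyloxy)phenyl]-8-iodochroman-4-one | O=C1CC(c2ccc(OCc3ccccc3)c(OCc3ccccc3)c2)Oc2c(I)c(OCc3ccccc3)cc(OCc3ccccc3)c21 | intermediate
9 | rac-5,7-bis(benzyloxy)-2-[3,4-bis(benzyloxy)phenyl]-3,8-diiodochroman-4-one | O=C1C(I)C(c2ccc(OCc3ccccc3)c(OCc3ccccc3)c2)Oc2c(I)c(OCc3ccccc3)cc(OCc3ccccc3)c21 | intermediate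
10 | 5,7-bis(benzyloxy)-2-[3,4-bis(benzyloxy)phenyl]-8-iodo-4H-chromen-4-one | O=c1cc(-c2ccc(OCc3ccccc3)c(OCc3ccccc3)c2)oc2c(I)c(OCc3ccccc3)cc(OCc3ccccc3)c12 | intermediate
11 | 4,5-bis(benzyloxy)-2-bromobenzaldehyde | O=Cc1cc(OCc2ccccc2)c(OCc2ccccc2)cc1Br | intermediate
12 | 1,2-bis(benzyloxy)-4-bromo-5-vinylbenzene | C=Cc1cc(OCc2ccccc2)c(OCc2ccccc2)cc1Br | intermediate
13 | [4,5-bis(benzyloxy)-2-vinylphenyl]lithium | [Li]c1cc(OCc2ccccc2)c(OCc2ccccc2)cc1C=C | intermediate
14 | 2-[4,5-bis(benzyloxy)-2-vinylphenyl]-4,4,5,5-tetramethyl-1,3,2-dioxaborolane | C=Cc1cc(OCc2ccccc2)c(OCc2ccccc2)cc1B1OC(C)(C)C(C)(C)O1 | intermediate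
15 | 5,7-bis(benzyloxy)-2-[3,4-bis(benzyloxy)phenyl]-8-[4,5-bis(benzyloxy)-2-vinylphenyl]-4H-chromen-4-one | C=Cc1cc(OCc2ccccc2)c(OCc2ccccc2)cc1-c1c(OCc2ccccc2)cc(OCc2ccccc2)c2c(=O)cc(-c3ccc(OCc4ccccc4)c(OCc4ccccc4)c3)oc12 | intermediate
16 | trimethyl orthoformate | COC(OC)OC | starting material
17 | 3,5-bis(benzyloxy)-2-(dimethoxymethyl)phenol | COC(OC)c1c(O)cc(OCc2ccccc2)cc1OCc1ccccc1 | intermediate
18 | 3,5-bis(benzyloxy)-6-(methoxymethylidene)cyclohexa-2,4-dien-1-one | COC=C1C(=O)C=C(OCc2ccccc2)C=C1OCc1ccccc1 | intermediate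
19 | 8-{2-[(2R,4R)-5,7-bis(benzyloxy)-4-methoxychroman-2-yl]-4,5-bis(benzyloxy)phenyl}-5,7-bis(benzyloxy)-2-[3,4-bis(benzyloxy)phenyl]-4H-chromen-4-one (2,4-cis) | CO[C@@H]1C[C@H](c2cc(OCc3ccccc3)c(OCc3ccccc3)cc2-c2c(OCc3ccccc3)cc(OCc3ccccc3)c3c(=O)cc(-c4ccc(OCc5ccccc5)c(OCc5ccccc5)c4)oc23)Oc2cc(OCc3ccccc3)cc(OCc3ccccc3)c21 | intermediate
20 | 8-{2-[(2R)-5,7-bis(benzyloxy)-4-hydroxychroman-2-yl]-4,5-bis(benzyloxy)phenyl}-5,7-bis(benzyloxy)-2-[3,4-bis(benzyloxy)phenyl]-4H-chromen-4-one (C4 left open, epimer mixture) | OC1C[C@H](c2cc(OCc3ccccc3)c(OCc3ccccc3)cc2-c2c(OCc3ccccc3)cc(OCc3ccccc3)c3c(=O)cc(-c4ccc(OCc5ccccc5)c(OCc5ccccc5)c4)oc23)Oc2cc(OCc3ccccc3)cc(OCc3ccccc3)c21 | intermediate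
21 | 8-{2-[(2R)-5,7-bis(benzyloxy)-4-oxochroman-2-yl]-4,5-bis(benzyloxy)phenyl}-5,7-bis(benzyloxy)-2-[3,4-bis(benzyloxy)phenyl]-4H-chromen-4-one | O=C1C[C@H](c2cc(OCc3ccccc3)c(OCc3ccccc3)cc2-c2c(OCc3ccccc3)cc(OCc3ccccc3)c3c(=O)cc(-c4ccc(OCc5ccccc5)c(OCc5ccccc5)c4)oc23)Oc2cc(OCc3ccccc3)cc(OCc3ccccc3)c21 | intermediate
22 | 8-{2-[(2R)-5,7-dihydroxy-4-oxochroman-2-yl]-4,5-dihydroxyphenyl}-2-(3,4-dihydroxyphenyl)-5,7-dihydroxy-4H-chromen-4-one (CNP0228504.1) | O=C1C[C@H](c2cc(O)c(O)cc2-c2c(O)cc(O)c3c(=O)cc(-c4ccc(O)c(O)c4)oc23)Oc2cc(O)cc(O)c21 | target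

**Step count and risks**

Total steps: 13. Longest linear sequence: 9 steps (3 → 4 → 5 → 7 → 10 → 15 → 19 → 20 → 21 → 22, that is steps 2, 3, 4, 5, 9, 10, 11, 12 and 13).

Steps most likely to fail:

Step 10 (Proposed new method). The counteranion may discriminate the faces poorly, the basic flavone carbonyl may sequester the catalytic proton, or the electron-rich styrene may oligomerise under acid. The fallback uses known chemistry, sets out from styrene 15 and rejoins the route at flavanone 21. Lemieux–Johnson cleavage of the vinyl group (OsO4 cat., NaIO4, 2,6-lutidine, dioxane/H2O) would give the biaryl aldehyde F1. Claisen–Schmidt condensation of F1 with acetophenone 4 (KOH, EtOH/THF) would give the 2'-hydroxychalcone F2. Oxa-Michael cyclisation (NaOAc, EtOH, reflux) would give the racemic flavanone octabenzyl ether F3. Asymmetric transfer hydrogenation run as a kinetic resolution (RuCl(p-cymene)[(S,S)-TsDPEN] or its antipode, whichever reduces the 2S ketone faster, HCO2H/Et3N, stopped near half conversion) would reduce the 2S enantiomer to the cis-(2S,4S)-flavan-4-ol F4. The unreacted (2R)-ketone is 21, separated by chromatography and carried into step 13.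

Step 11. After ionisation at C4, loss of H3 to the flav-3-ene or Friedel–Crafts attack on ring A of a second molecule may compete with capture by water. The fallback sets out from 19 and rejoins at 21, bypassing 20 and step 12. Oxidation with DDQ in CH2Cl2/pH 7 buffer at 0 °C would abstract hydride from C4 to give the methoxy-stabilised oxocarbenium ion, water would add, and the hemiketal would collapse to the ketone with loss of methanol. No new compound arises on this path (F0).

Step 9. Slow transmetalation at the hindered axis may let protodeboronation of 14 or Heck-type consumption of the vinyl group take over. The fallback sets out from bromide 12 and rejoins at 15. Aryllithium 13, generated as in step 8, would be transmetalated with ZnCl2 in THF to the arylzinc chloride F5. Negishi coupling of F5 with iodide 10 (Pd(OAc)2, SPhos, THF, 60 °C) needs neither water nor base, so the deboronation pathway is removed.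

**Further compounds**

F1 | step 10 | 4,5-bis(benzyloxy)-2-{5,7-bis(benzyloxy)-2-[3,4-bis(benzyloxy)phenyl]-4-oxo-4H-chromen-8-yl}benzaldehyde | O=Cc1cc(OCc2ccccc2)c(OCc2ccccc2)cc1-c1c(OCc2ccccc2)cc(OCc2ccccc2)c2c(=O)cc(-c3ccc(OCc4ccccc4)c(OCc4ccccc4)c3)oc12
F2 | step 10 | (E)-2'-hydroxychalcone from F1 and 4 | O=C(/C=C/c1cc(OCc2ccccc2)c(OCc2ccccc2)cc1-c1c(OCc2ccccc2)cc(OCc2ccccc2)c2c(=O)cc(-c3ccc(OCc4ccccc4)c(OCc4ccccc4)c3)oc12)c1c(O)cc(OCc2ccccc2)cc1OCc1ccccc1
F3 | step 10 | racemic flavanone octabenzyl ether | O=C1CC(c2cc(OCc3ccccc3)c(OCc3ccccc3)cc2-c2c(OCc3ccccc3)cc(OCc3ccccc3)c3c(=O)cc(-c4ccc(OCc5ccccc5)c(OCc5ccccc5)c4)oc23)Oc2cc(OCc3ccccc3)cc(OCc3ccccc3)c21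
F4 | step 10 | cis-(2S,4S)-flavan-4-ol octabenzyl ether | O[C@H]1C[C@@H](c2cc(OCc3ccccc3)c(OCc3ccccc3)cc2-c2c(OCc3ccccc3)cc(OCc3ccccc3)c3c(=O)cc(-c4ccc(OCc5ccccc5)c(OCc5ccccc5)c4)oc23)Oc2cc(OCc3ccccc3)cc(OCc3ccccc3)c21
F0 | step 11 | none | none
F5 | step 9 | [4,5-bis(benzyloxy)-2-vinylphenyl]zinc chloride | Cl[Zn]c1cc(OCc2ccccc2)c(OCc2ccccc2)cc1C=C
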